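**Kukoamine A by twofold Mitsunobu N-alkylation of an acyl carbamate: synthesis design**

## The problem

Kukoamine A (14) is an acyclic, twofold-symmetric tetraamine. It is a spermine chain (3, 4 and 3 carbons between four nitrogens) whose two outer nitrogens carry 3-(3,4-dihydroxyphenyl)propanoyl groups, while the two inner nitrogens remain free secondary amines. There is no stereocentre and no ring beyond the two benzene rings, so nothing has to be controlled in space. The task is chain assembly and the pairwise distinction of four nitrogens: the outer pair acylated, the inner pair not. The two catechols are oxidised to ortho-quinones by air as soon as base is present, and the product is a very polar polyamine that is best handled as a salt. The last steps must therefore be non-basic and non-oxidising, and should leave only volatile or filterable residues. A further trap lies in the central four-carbon unit: an amine carrying a 4-halobutyl group closes to a pyrrolidine faster than it meets a second amine, so that unit is best brought in with both nitrogens already attached. The feature that opens the key step is that each amide nitrogen (N1 and N12) is bound to a primary CH2, namely C1 of a trimethylene arm that ends at N4 or N9. If that nitrogen arrives carrying the dihydrocaffeoyl group and a second carbonyl (a carbamate), its N–H is acidic enough to be alkylated by a primary alcohol under redox-dehydration conditions. The symmetry then lets both N–CH2 bonds form in one operation on a symmetric diol.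

## Retrosynthesis

**Protecting groups.** The target 14 is traced back to its tetrabenzyl ether 13 by cutting the four phenolic O–benzyl bonds, and 13 to the tetracarbamate 12 by cutting four N–Boc bonds. Benzyl ethers are chosen for the catechols because they survive base, hydride, phosphine and anhydrous acid and leave by hydrogenolysis as toluene. Boc is chosen on all four nitrogens because one acid treatment removes the inner carbamates and converts the outer N-acyl carbamates into the secondary amides. Acidolysis is placed before hydrogenolysis so that the catechols are unveiled last, in an acidic and reducing medium.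

**Key disconnection.** Compound 12 is cut at the two bonds between the amide nitrogens and C1 of the propyl arms, giving two molecules of the N–H acidic acyl carbamate 6 and the symmetric diol 11. The neighbouring cut, at the amide C(O)–N bonds, would need a spermine chain in which the outer nitrogens are free and the inner ones blocked, which costs a selective protection sequence. With the chosen cut the chain ends are oxygen until the key step and the inner nitrogens are carbamates from the moment they are made, so no amine ever competes with another. The precursors are of about half the size, and one of them (11) is symmetric. The forward reaction must alkylate a weakly acidic imide-type N–H at nitrogen, twice, and faster than the flanking Boc carbonyl can attack the activated carbinol carbon.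

**Acyl carbamate 6.** This is cut at the N–acyl bond into the acid 3 (via its chloride 5) and tert-butyl carbamate 4. Acid 3 is dihydrocaffeic acid 1 with both phenols benzylated (via the benzyl ester 2). The acid already holds every carbon of the side chain at the right oxidation level. The forward reaction is the N-acylation of a carbamate anion.

**Diol 11.** Functional group interconversion leads to the diester 10. Compound 10 is cut at the two N–CH2 bonds of the arms, which in the forward sense are conjugate additions of butane-1,4-diamine 7 to methyl acrylate 8 (via the bis(amino ester) 9), followed by Boc protection in the same flask. The alternative cut at the N–C bonds of the butane unit would join an amino alcohol to a four-carbon bis-electrophile and runs into the pyrrolidine closure named above. With 7 the four-carbon unit arrives with both nitrogens in place, and each primary amine needs to add only once.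

## Roads not taken

**Alternative 1:** The cut is at the bond between each amide carbonyl and its α-carbon. In the forward step two equivalents of the arylethyl Grignard reagent A3 (catechol masked as an acetonide) add to the bis-isocyanate A2, giving the bis-amide A1 after protonation.
- Merits: the secondary amide N–H is formed directly, the magnesium amidate does not add a second time, and one acid treatment would remove both the Boc groups and the acetonides. That endgame is one step shorter than the chosen one and is the real advantage of this road.
- Weak points: A2 is a moisture-sensitive aliphatic bis-isocyanate that can only be made by phosgenating the outer nitrogens of a spermine chain whose inner nitrogens are already carbamates, so the nitrogen differentiation problem returns in full. A3 needs its own preparation of several steps and is prone to homocoupling when formed. A Grignard reagent would also have to discriminate between isocyanate and carbamate carbonyls.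
- Comparison: the chosen plan uses commercial dihydrocaffeic acid with its whole carbon chain, needs no organometallic reagent and no phosgene, and never has to distinguish nitrogens. It pays with one more deprotection step.

**Alternative 2:** The cut is at the two bonds between the inner nitrogens and the central butane unit. Two molecules of the sulfonamide A5 are alkylated by 1,4-dibromobutane A6 under K2CO3 to give A4. A thiolate then removes the sulfonyl groups and hydrogenolysis the benzyl ethers.
- Merits: alkylation of 2-nitrobenzenesulfonamides is among the most reliable ways to make a secondary amine. The sulfonamide reacts only once, and after the first substitution it has no N–H left, so the pyrrolidine closure is impossible. The amide N–H is far too weakly acidic to interfere. A5 would come from acid 3 in two operations. The whole route is about one step shorter than the chosen one, and its key step rests on firmer precedent. In both respects this road is better.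
- Weak points: the nitroarenes forbid any hydrogenation before the sulfonyl groups are gone. The free, polar diamine and the sulfur by-products of the thiolate step therefore appear immediately before the palladium-catalysed step. The three-carbon diamine must also be desymmetrised statistically.
- Comparison: the chosen plan carries only carbamates and benzyl ethers and no sulfur at any stage. Its nitrogen deprotection gives only gases, and the product of that step can be isolated as a salt by trituration. It accepts in exchange a less common alkylation of an acyl carbamate.

**Alternative 3:** The cut is at the aryl–Cβ bonds. The bis-acrylamide A8 is coupled with two molecules of the aryl bromide A9 under Pd(OAc)2 and P(o-tolyl)3 to give the bis-cinnamamide A7. Hydrogenation then saturates both alkenes and cleaves the benzyl ethers in one step, and acid removes the Boc groups.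
- Merits: Heck arylation of acrylamides is dependable and β-selective, the alkene geometry is irrelevant, and the hydrogenation does double duty. The key step is better precedented than the chosen one.
- Weak points: A9 is an electron-rich bromide that adds slowly to palladium and needs heating, at which acrylamides tend to polymerise. Both ends must couple completely or the mono-arylated material has to be separated. A8 again requires the outer nitrogens of a spermine chain to be told apart from the inner ones. Unsaturation is introduced only to be removed.
- Comparison: the step counts are comparable. The chosen plan needs no cross-coupling, starts from the acid at the correct oxidation level and makes the outer/inner nitrogen distinction automatically.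

Key step: step 5

## Route

Assumption: the amines 13 and 14 are isolated as their bis-hydrochloride salts but are named, drawn and counted as the free bases; the salt-forming HCl is not treated as a reagent that adds atoms.

Step 1
Reactants: 1 3-(3,4-dihydroxyphenyl)propanoic acid (dihydrocaffeic acid)
Product: 3 3-[3,4-bis(benzyloxy)phenyl]propanoic acid, via benzyl ester 2 (not isolated)
Conditions: BnBr (3.5 equiv), K2CO3, DMF, 60 °C, under N2; then NaOH, MeOH–H2O, 60 °C; acidify with aq HCl
Reagents that add atoms: benzyl bromide, BrCc1ccccc1; sodium hydroxide, [Na+].[OH-] (its oxygen ends in the carboxyl group)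
Why: Williamson O-alkylation of both phenoxides and of the carboxylate gives the tribenzylated ester 2; saponification then cleaves only the benzyl ester, because aryl benzyl ethers are inert to hydroxide. Exclusion of air protects the catechol until it is capped.

Step 2
Reactants: 3 3-[3,4-bis(benzyloxy)phenyl]propanoic acid; 4 tert-butyl carbamate (2.2 equiv)
Product: 6 tert-butyl {3-[3,4-bis(benzyloxy)phenyl]propanoyl}carbamate, via acid chloride 5 (not isolated)
Conditions: (COCl)2, cat. DMF, CH2Cl2, 0 °C to rt, evaporate; then added to 4 and LiN(SiMe3)2 (2.1 equiv), THF, −78 to 0 °C; aq NH4Cl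
Reagents that add atoms: oxalyl chloride, O=C(Cl)C(=O)Cl (supplies only the chlorine of 5)
Why: The acid chloride acylates the N-lithio carbamate, the same N-acylation of a carbamate anion that is routine for lithiated oxazolidinones. The second equivalent of anion takes up the more acidic imide-type N–H of 6, and addition of 5 to an excess of anion suppresses diacylation.

Step 3
Reactants: 7 butane-1,4-diamine (putrescine); 8 methyl acrylate (2.0 equiv)
Product: 10 dimethyl 3,3'-{butane-1,4-diylbis[(tert-butoxycarbonyl)imino]}dipropanoate, via bis(amino ester) 9 (not isolated)
Conditions: MeOH, 0 °C to rt; then Boc2O (2.3 equiv), rt; wash with dilute aq citric acid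
Reagents that add atoms: di-tert-butyl dicarbonate, CC(C)(C)OC(=O)OC(=O)OC(C)(C)C
Why: Aza-Michael addition of each primary amine to one acrylate; a second addition at the resulting secondary β-amino ester is much slower at room temperature, so stoichiometry should control the outcome. Boc protection in the same flask turns 9 into a neutral dicarbamate, and over-alkylated by-products, which keep a basic nitrogen, are removed by the acid wash.

Step 4
Reactants: 10 dimethyl 3,3'-{butane-1,4-diylbis[(tert-butoxycarbonyl)imino]}dipropanoate
Product: 11 di-tert-butyl butane-1,4-diylbis[(3-hydroxypropyl)carbamate]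
Conditions: LiBH4, THF, 0 °C to rt; aqueous work-up
Reagents that add atoms: none
Why: Chemoselective ester reduction; LiBH4 takes methyl esters to primary alcohols and leaves tert-butyl carbamates untouched.

Step 5
Reactants: 6 tert-butyl {3-[3,4-bis(benzyloxy)phenyl]propanoyl}carbamate (3 equiv); 11 di-tert-butyl butane-1,4-diylbis[(3-hydroxypropyl)carbamate]
Product: 12 N1,N4,N9,N12-tetrakis(tert-butoxycarbonyl)-N1,N12-bis{3-[3,4-bis(benzyloxy)phenyl]propanoyl}spermine
Conditions: PBu3 (3 equiv), 1,1'-(azodicarbonyl)dipiperidine (3 equiv), toluene, about 0.4 M in 11, 0 °C to rt
Reagents that add atoms: none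
Why: Mitsunobu reaction in its tributylphosphine/azodicarboxamide variant: PBu3 adds to the azo compound to give a phosphonium–hydrazide betaine, which is more basic than the one from PPh3 and an azodicarboxylate and should therefore remove the N–H proton of 6, acidified by the acyl and the Boc carbonyl on either side. Each primary hydroxyl of 11 is transferred to phosphorus as an alkoxyphosphonium ion, and the nitrogen of the acyl carbamate anion displaces tributylphosphine oxide at the primary carbon by SN2, once at each end, forming the two N–CH2 bonds. The closest known reaction type is the Mitsunobu N-alkylation of imides, imidodicarbonates and N-acyl carbamates by primary alcohols. No ring closes and no stereocentre is formed. The step needs N- over O-alkylation of the ambident anion, which is expected as for other imide anions at an unhindered primary carbon. It also needs intermolecular attack to outrun closure of the neighbouring Boc carbonyl oxygen onto the activated carbon, which would give a six-membered cyclic carbamate with loss of isobutene; the excess of 6, the high concentration and a betaine that keeps the nucleophile ionised are chosen to secure this. Double rather than single alkylation follows from the excess of reagents, since the two ends are ten atoms apart and react independently; unreacted 6 is recoverable.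

Step 6
Reactants: 12 N1,N4,N9,N12-tetrakis(tert-butoxycarbonyl)-N1,N12-bis{3-[3,4-bis(benzyloxy)phenyl]propanoyl}spermine
Product: 13 N1,N12-bis{3-[3,4-bis(benzyloxy)phenyl]propanoyl}spermine
Conditions: 4 M HCl in dioxane, CH2Cl2, 0 °C to rt; evaporate, triturate with Et2O
Reagents that add atoms: none
Why: Acidolysis of tert-butyl carbamates: the two N-acyl carbamates collapse to secondary amides and the two inner carbamates to ammonium chlorides, all four Boc groups leaving as isobutene and CO2. Benzyl aryl ethers and amides are stable to anhydrous HCl at room temperature, and chloride intercepts the tert-butyl cation before it can alkylate the electron-rich rings.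

Step 7
Reactants: 13 N1,N12-bis{3-[3,4-bis(benzyloxy)phenyl]propanoyl}spermine
Product: 14 Kukoamine A, N1,N12-bis[3-(3,4-dihydroxyphenyl)propanoyl]spermine
Conditions: H2 (1 atm), 10% Pd/C, MeOH, rt; filter under argon
Reagents that add atoms: none
Why: Catalytic hydrogenolysis of the four benzyl aryl ethers. The protonated amines should neither bind the catalyst nor be alkylated reductively, and the acidic, reducing medium protects the liberated catechols from autoxidation.

## Compound list

1 | 3-(3,4-dihydroxyphenyl)propanoic acid (dihydrocaffeic acid) | O=C(O)CCc1ccc(O)c(O)c1 | starting material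
2 | benzyl 3-[3,4-bis(benzyloxy)phenyl]propanoate | O=C(OCc1ccccc1)CCc1ccc(OCc2ccccc2)c(OCc2ccccc2)c1 | intermediate
3 | 3-[3,4-bis(benzyloxy)phenyl]propanoic acid | O=C(O)CCc1ccc(OCc2ccccc2)c(OCc2ccccc2)c1 | intermediate
4 | tert-butyl carbamate | NC(=O)OC(C)(C)C | starting material
5 | 3-[3,4-bis(benzyloxy)phenyl]propanoyl chloride | O=C(Cl)CCc1ccc(OCc2ccccc2)c(OCc2ccccc2)c1 | intermediate
6 | tert-butyl {3-[3,4-bis(benzyloxy)phenyl]propanoyl}carbamate | O=C(CCc1ccc(OCc2ccccc2)c(OCc2ccccc2)c1)NC(=O)OC(C)(C)C | intermediate
7 | butane-1,4-diamine (putrescine) | NCCCCN | starting material
8 | methyl acrylate | C=CC(=O)OC | starting material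
9 | dimethyl 3,3'-(butane-1,4-diyldiimino)dipropanoate | COC(=O)CCNCCCCNCCC(=O)OC | intermediate
10 | dimethyl 3,3'-{butane-1,4-diylbis[(tert-butoxycarbonyl)imino]}dipropanoate | COC(=O)CCN(C(=O)OC(C)(C)C)CCCCN(C(=O)OC(C)(C)C)CCC(=O)OC | intermediate
11 | di-tert-butyl butane-1,4-diylbis[(3-hydroxypropyl)carbamate] | OCCCN(C(=O)OC(C)(C)C)CCCCN(C(=O)OC(C)(C)C)CCCO | intermediate
12 | N1,N4,N9,N12-tetrakis(tert-butoxycarbonyl)-N1,N12-bis{3-[3,4-bis(benzyloxy)phenyl]propanoyl}spermine | O=C(CCc1ccc(OCc2ccccc2)c(OCc2ccccc2)c1)N(C(=O)OC(C)(C)C)CCCN(C(=O)OC(C)(C)C)CCCCN(C(=O)OC(C)(C)C)CCCN(C(=O)OC(C)(C)C)C(=O)CCc1ccc(OCc2ccccc2)c(OCc2ccccc2)c1 | intermediate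
13 | N1,N12-bis{3-[3,4-bis(benzyloxy)phenyl]propanoyl}spermine | O=C(CCc1ccc(OCc2ccccc2)c(OCc2ccccc2)c1)NCCCNCCCCNCCCNC(=O)CCc1ccc(OCc2ccccc2)c(OCc2ccccc2)c1 | intermediate
14 | Kukoamine A | O=C(CCc1ccc(O)c(O)c1)NCCCNCCCCNCCCNC(=O)CCc1ccc(O)c(O)c1 | target

## Step count and risks

Total step count: 7. Longest linear sequence: 5 steps (steps 1, 2, 5, 6, 7; the diol branch 3, 4, 5, 6, 7 is equally long).

**Step 5 (key step).**
- Risk: the N–H of 6 may be deprotonated too slowly, so that the alkoxyphosphonium ion is consumed first by the flanking Boc carbonyl (closure to a six-membered cyclic carbamate with loss of the tert-butyl group) or by the hydrazide anion. Part of the ambident anion may also react at oxygen, and the reaction may stop after one end has been alkylated.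
- Fallback: this abandons the alkylation of an acyl nitrogen and makes the amide bonds by acylation. It sets out from 11 and 3. Diol 11 is converted by a Mitsunobu reaction with diphenylphosphoryl azide (PPh3, diisopropyl azodicarboxylate, THF) into di-tert-butyl butane-1,4-diylbis[(3-azidopropyl)carbamate] F1; azide is a nucleophile strong and acidic enough to outrun the cyclisation. Hydrogenation of F1 (H2, Pd/C, EtOH) gives di-tert-butyl butane-1,4-diylbis[(3-aminopropyl)carbamate] F2. Carbodiimide coupling of F2 with two equivalents of acid 3 (EDC·HCl, HOBt, CH2Cl2) gives N4,N9-di-Boc-N1,N12-bis{3-[3,4-bis(benzyloxy)phenyl]propanoyl}spermine F3. Treatment of F3 with HCl in dioxane returns to the route at 13.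

**Step 2.**
- Risk: a second acylation of the product anion may lead to the N,N-diacyl carbamate, the strongly basic medium may turn the acid chloride into a ketene, and on standing the acid chloride may acylate its own electron-rich ring.
- Fallback: this sets out from 3 (through its chloride 5) and returns at 6. Chloride 5 is treated with aqueous ammonia to give 3-[3,4-bis(benzyloxy)phenyl]propanamide F4. Heating F4 with oxalyl chloride in 1,2-dichloroethane converts it into 3-[3,4-bis(benzyloxy)phenyl]propanoyl isocyanate F5, which is not isolated. Addition of tert-butanol to F5 gives 6. No strong base is involved.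

**Step 3.**
- Risk: each nitrogen may add acrylate twice or not at all, giving a statistical mixture that lowers the amount of symmetric product; slow aminolysis of the ester by the amine may add oligomers.
- Fallback: this sets out from 7 and returns at 11, replacing steps 3 and 4. Diamine 7 is sulfonylated with 2-nitrobenzenesulfonyl chloride and Et3N to N,N'-butane-1,4-diylbis(2-nitrobenzenesulfonamide) F6. Each sulfonamide can be alkylated only once, and treatment with 3-bromopropan-1-ol and K2CO3 in DMF gives N,N'-butane-1,4-diylbis[N-(3-hydroxypropyl)-2-nitrobenzenesulfonamide] F7. Thiophenol and K2CO3 in acetonitrile release 3,3'-(butane-1,4-diyldiimino)dipropan-1-ol F8, which is not isolated but treated in the same flask with di-tert-butyl dicarbonate to give 11.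

**Step 7.**
- Risk: hydrogenolysis may stall at partly debenzylated salts of low solubility, and any amine that is not protonated may slow the catalyst or be methylated by the solvent.
- Fallback: the order of the last two steps is reversed, setting out from 12 and returning at 14. Compound 12, which has no basic nitrogen, is hydrogenolysed (H2, Pd/C, EtOAc–EtOH) to N1,N4,N9,N12-tetrakis(tert-butoxycarbonyl)-N1,N12-bis[3-(3,4-dihydroxyphenyl)propanoyl]spermine F9. Treatment of F9 with HCl in dioxane in the presence of a cation scavenger then gives 14 directly.

## Further compounds

F1 | step 5 | di-tert-butyl butane-1,4-diylbis[(3-azidopropyl)carbamate] | [N-]=[N+]=NCCCN(C(=O)OC(C)(C)C)CCCCN(C(=O)OC(C)(C)C)CCCN=[N+]=[N-]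
F2 | step 5 | di-tert-butyl butane-1,4-diylbis[(3-aminopropyl)carbamate] | NCCCN(C(=O)OC(C)(C)C)CCCCN(C(=O)OC(C)(C)C)CCCN
F3 | step 5 | N4,N9-di-Boc-N1,N12-bis{3-[3,4-bis(benzyloxy)phenyl]propanoyl}spermine | O=C(CCc1ccc(OCc2ccccc2)c(OCc2ccccc2)c1)NCCCN(C(=O)OC(C)(C)C)CCCCN(C(=O)OC(C)(C)C)CCCNC(=O)CCc1ccc(OCc2ccccc2)c(OCc2ccccc2)c1
F4 | step 2 | 3-[3,4-bis(benzyloxy)phenyl]propanamide | NC(=O)CCc1ccc(OCc2ccccc2)c(OCc2ccccc2)c1
F5 | step 2 | 3-[3,4-bis(benzyloxy)phenyl]propanoyl isocyanate | O=C=NC(=O)CCc1ccc(OCc2ccccc2)c(OCc2ccccc2)c1
F6 | step 3 | N,N'-butane-1,4-diylbis(2-nitrobenzenesulfonamide) | O=S(=O)(NCCCCNS(=O)(=O)c1ccccc1[N+](=O)[O-])c1ccccc1[N+](=O)[O-]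
F7 | step 3 | N,N'-butane-1,4-diylbis[N-(3-hydroxypropyl)-2-nitrobenzenesulfonamide] | OCCCN(CCCCN(CCCO)S(=O)(=O)c1ccccc1[N+](=O)[O-])S(=O)(=O)c1ccccc1[N+](=O)[O-]
F8 | step 3 | 3,3'-(butane-1,4-diyldiimino)dipropan-1-ol | OCCCNCCCCNCCCO
F9 | step 7 | N1,N4,N9,N12-tetrakis(tert-butoxycarbonyl)-N1,N12-bis[3-(3,4-dihydroxyphenyl)propanoyl]spermine | O=C(CCc1ccc(O)c(O)c1)N(C(=O)OC(C)(C)C)CCCN(C(=O)OC(C)(C)C)CCCCN(C(=O)OC(C)(C)C)CCCN(C(=O)OC(C)(C)C)C(=O)CCc1ccc(O)c(O)c1
A1 | alternative 1 | N4,N9-di-Boc-N1,N12-bis[3-(2,2-dimethyl-1,3-benzodioxol-5-yl)propanoyl]spermine | O=C(CCc1ccc2OC(C)(C)Oc2c1)NCCCN(C(=O)OC(C)(C)C)CCCCN(C(=O)OC(C)(C)C)CCCNC(=O)CCc1ccc2OC(C)(C)Oc2c1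
A2 | alternative 1 | di-tert-butyl butane-1,4-diylbis[(3-isocyanatopropyl)carbamate] | O=C=NCCCN(C(=O)OC(C)(C)C)CCCCN(C(=O)OC(C)(C)C)CCCN=C=O
A3 | alternative 1 | [2-(2,2-dimethyl-1,3-benzodioxol-5-yl)ethyl]magnesium bromide | CC1(C)Oc2ccc(CC[Mg]Br)cc2O1
A4 | alternative 2 | N4,N9-bis(2-nitrophenylsulfonyl)-N1,N12-bis{3-[3,4-bis(benzyloxy)phenyl]propanoyl}spermine | O=C(CCc1ccc(OCc2ccccc2)c(OCc2ccccc2)c1)NCCCN(S(=O)(=O)c1ccccc1[N+](=O)[O-])CCCCN(S(=O)(=O)c1ccccc1[N+](=O)[O-])CCCNC(=O)CCc1ccc(OCc2ccccc2)c(OCc2ccccc2)c1
A5 | alternative 2 | 3-[3,4-bis(benzyloxy)phenyl]-N-(3-{[(2-nitrophenyl)sulfonyl]amino}propyl)propanamide | O=C(CCc1ccc(OCc2ccccc2)c(OCc2ccccc2)c1)NCCCNS(=O)(=O)c1ccccc1[N+](=O)[O-]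
A6 | alternative 2 | 1,4-dibromobutane | BrCCCCBr
A7 | alternative 3 | N4,N9-di-Boc-N1,N12-bis[(E)-3-(3,4-bis(benzyloxy)phenyl)acryloyl]spermine | O=C(/C=C/c1ccc(OCc2ccccc2)c(OCc2ccccc2)c1)NCCCN(C(=O)OC(C)(C)C)CCCCN(C(=O)OC(C)(C)C)CCCNC(=O)/C=C/c1ccc(OCc2ccccc2)c(OCc2ccccc2)c1
A8 | alternative 3 | N4,N9-di-Boc-N1,N12-diacryloylspermine | C=CC(=O)NCCCN(C(=O)OC(C)(C)C)CCCCN(C(=O)OC(C)(C)C)CCCNC(=O)C=C
A9 | alternative 3 | 4-bromo-1,2-bis(benzyloxy)benzene | Brc1ccc(OCc2ccccc2)c(OCc2ccccc2)c1
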